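**Plan**
1. Labdane numbering is used: ring A is C1–C5 plus C10, ring B is C5–C10, and the side chain is C11–C15 followed by the arene. Ring B is a cyclohexene whose only double bond, C8=C9, lies across the ring from C5–C6. The C1–C2–C3–C4 chain of ring A already ties C10 to C5. C5–C10 and C6–C7 are therefore cut together (retro-Diels–Alder) to give an acyclic chain with diene C7=C8–C9=C10 and dienophile C5=C6.
2. The unactivated C5=C6 is armed with a removable acyl group on C6, an N-acyl (R)-4-benzyloxazolidinone. It serves as activator, chelation site and the only source of chirality, and its carbon later leaves as CO2.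
3. The remaining cuts of the chain are C5=C6 (Horner–Wadsworth–Emmons), C14–C15 and C13–CH3 (carboalumination/benzylation), C11–C12 (propargylation), C1–C10 (B-alkyl Suzuki) and C8–C9 (carbomagnesiation of but-2-yn-1-ol).
4. Forward, the tetrasubstituted C9=C10 alkene is made first and the chain is grown from it in both directions. Rings A and B then arise together in step 11, and helper removal and deprotection finish the route.
5. The C9=C10 geometry comes from anti-carbomagnesiation and C13=C14 from syn-carboalumination. The trans C5-H/C10-CH3 relation comes from the diene geometry plus an endo transition state, and the absolute configuration (5R,10R) from the auxiliary.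

Key step: step 11

Assumption: compounds 1, 3, 4, 10, 14, 18 and 19 are taken as commercial. The face selectivity of step 11 is assigned from the chelated s-cis model of N-enoyl oxazolidinones.

**Step 1**
Reactants: 1 2,2-dimethylpent-4-en-1-ol
Product: 2 tert-butyl[(2,2-dimethylpent-4-en-1-yl)oxy]dimethylsilane
Conditions: TBSCl, imidazole, DMF, rt
Reagents that add atoms: tert-butyldimethylsilyl chloride, CC(C)(C)[Si](C)(C)Cl
Why: Standard silylation of a primary alcohol masks the future C5 oxygen through the borane, organolithium and bromination steps.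

**Step 2**
Reactants: 3 but-2-yn-1-ol; 4 isopropenylmagnesium bromide
Product: 6 (2Z)-3-iodo-2-(prop-1-en-2-yl)but-2-en-1-ol, via chelated alkenylmagnesium alkoxide 5 (not isolated)
Conditions: 4 (3 equiv), CuI (10 mol %), THF, 0 °C to 45 °C; then I2, THF, -40 °C to 0 °C
Reagents that add atoms: iodine, II
Why: In this copper-catalysed anti-carbomagnesiation of a propargylic alcohol the magnesium alkoxide directs the alkenyl group to the proximal alkyne carbon (C9) and holds Mg on C10 cis to CH2O in a five-membered chelate, so iodinolysis with retention should fix the C9=C10 geometry (CH3 cis to isopropenyl, I cis to CH2OH).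

**Step 3**
Reactants: 2 TBS ether of 2,2-dimethylpent-4-en-1-ol; 6 dienyl iodide
Product: 8 (2Z)-8-[(tert-butyldimethylsilyl)oxy]-3,7,7-trimethyl-2-(prop-1-en-2-yl)oct-2-en-1-ol, via alkylborane 7 (not isolated)
Conditions: 2, 9-BBN, THF, rt; then 6, PdCl2(dppf) (5 mol %), AsPh3, Cs2CO3, DMF/H2O, rt to 50 °C
Reagents that add atoms: none
Why: Anti-Markovnikov hydroboration followed by B-alkyl Suzuki–Miyaura coupling forms C1–C10, and since oxidative addition to zerovalent palladium and reductive elimination retain alkene geometry, the tether should end cis to C11.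

**Step 4**
Reactants: 8 dienol
Product: 9 {[(6Z)-7-(bromomethyl)-2,2,6,8-tetramethylnona-6,8-dien-1-yl]oxy}(tert-butyl)dimethylsilane
Conditions: CBr4, PPh3, CH2Cl2, -20 °C to 0 °C; used without storage
Reagents that add atoms: carbon tetrabromide, BrC(Br)(Br)Br
Why: The Appel reaction displaces the oxyphosphonium group at the primary allylic carbon by SN2, which in geraniol-type alcohols proceeds without allylic shift or loss of alkene geometry.

**Step 5**
Reactants: 9 allylic bromide; 10 1-(trimethylsilyl)propyne
Product: 12 tert-butyldimethyl({(6E)-2,2,6,8-tetramethyl-7-[4-(trimethylsilyl)but-3-yn-1-yl]nona-6,8-dien-1-yl}oxy)silane, via lithiated silylpropyne 11 (not isolated)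
Conditions: 10, n-BuLi, THF, -78 °C to -20 °C; then 9, -78 °C to -20 °C
Reagents that add atoms: none
Why: Alkylation of 3-lithio-1-(trimethylsilyl)propyne by a primary allylic bromide forms C11–C12, because the silyl group favours the propargylic product and the SN2' site C10 is fully substituted.

**Step 6**
Reactants: 12 bis-silyl dienyne
Product: 13 (6E)-7-(but-3-yn-1-yl)-2,2,6,8-tetramethylnona-6,8-dien-1-ol
Conditions: TBAF (3 equiv), THF, rt
Reagents that add atoms: none
Why: Fluoride-induced desilylation cleaves the O–Si and the C(sp)–Si bonds in one operation and touches nothing else.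

**Step 7**
Reactants: 13 dienynol; 14 methyl 3-(bromomethyl)-4-methoxybenzoate
Product: 16 methyl 3-[(2E,6E)-12-hydroxy-3,7,11,11-tetramethyl-6-(prop-1-en-2-yl)dodeca-2,6-dien-1-yl]-4-methoxybenzoate, via alkenylalane 15 (not isolated)
Conditions: Me3Al (4 equiv), Cp2ZrCl2 (0.3 equiv), CH2Cl2, 0 °C to rt; volatiles removed; then 14, Pd(PPh3)4 (5 mol %), THF, rt
Reagents that add atoms: trimethylaluminium, C[Al](C)C
Why: Zirconium-catalysed syn-methylalumination of the terminal alkyne (Negishi carboalumination, the free alcohol being carried as its aluminium alkoxide) sets E-C13=C14, and palladium-catalysed coupling of the alkenylalane with the benzylic bromide forms C14–C15 with retention.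

**Step 8**
Reactants: 16 tetraenol
Product: 17 methyl 4-methoxy-3-[(2E,6E)-3,7,11,11-tetramethyl-12-oxo-6-(prop-1-en-2-yl)dodeca-2,6-dien-1-yl]benzoate
Conditions: Dess–Martin periodinane, NaHCO3, CH2Cl2, 0 °C to rt
Reagents that add atoms: none
Why: Buffered Dess–Martin oxidation of the neopentyl alcohol should give a non-enolisable aldehyde and leave the diene, the alkenes and the arene intact.

**Step 9**
Reactants: 18 diethylphosphonoacetic acid; 19 (R)-4-benzyl-1,3-oxazolidin-2-one
Product: 21 diethyl {2-[(4R)-4-benzyl-2-oxo-1,3-oxazolidin-3-yl]-2-oxoethyl}phosphonate, via mixed anhydride 20 (not isolated)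
Conditions: 18, PivCl, Et3N, THF, -20 °C; then LiCl, 19, rt
Reagents that add atoms: none
Why: In this N-acylation of the oxazolidinone through a mixed pivalic anhydride the nucleophile attacks the less hindered carbonyl, and the stereocentre of 19 is not involved.

**Step 10**
Reactants: 17 aldehyde; 21 phosphonate
Product: 22 methyl 3-[(2E,6E,12E)-14-[(4R)-4-benzyl-2-oxo-1,3-oxazolidin-3-yl]-3,7,11,11-tetramethyl-14-oxo-6-(prop-1-en-2-yl)tetradeca-2,6,12-trien-1-yl]-4-methoxybenzoate
Conditions: LiCl, i-Pr2NEt, MeCN, rt
Reagents that add atoms: none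
Why: The Horner–Wadsworth–Emmons reaction in its mild LiCl/amine form is E-selective with alpha-quaternary aldehydes and installs C6 together with the activating and directing group.

**Step 11**
Reactants: 22 trienimide
Product: 23 (4R)-4-benzyl-3-{[(1R,4aR,8aR)-4-{(3E)-5-[2-methoxy-5-(methoxycarbonyl)phenyl]-3-methylpent-3-en-1-yl}-3,4a,8,8-tetramethyl-1,2,4a,5,6,7,8,8a-octahydronaphthalen-1-yl]carbonyl}-1,3-oxazolidin-2-one (labdane positions 5R,6R,10R; trans-decalin, C6 acyl group cis to H5)
Conditions: Me2AlCl (3 equiv), CH2Cl2, -30 °C to rt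
Reagents that add atoms: none
Why: Two equivalents of Me2AlCl should turn the imide into its cationic Me2Al chelate, which locks the enoyl unit s-cis and lowers its LUMO, and the diene C7=C8–C9=C10 then adds suprafacially across C5=C6 in a concerted asynchronous [4+2] cycloaddition that forms C5–C10 and C6–C7 and leaves the new pi bond exactly at C8=C9. The closest known reaction type is the auxiliary-controlled, dialkylaluminium chloride-promoted intramolecular Diels–Alder reaction of (E)-2,8,10-trienoyl oxazolidinones (1,7,9-decatriene class), and forming a methyl-bearing quaternary carbon at a diene terminus with an inside methyl group has its parallel in the cycloadditions of 1-vinyl-2,6,6-trimethylcyclohexene. Ring B closes as the six-membered cycloadduct ring, and ring A closes at the same moment in the fused (type 1) mode because the four-carbon tether C1–C4, folded chair-like and helped by the gem-dimethyl group on C4, spans C10 and C5. The trans relation of C10-CH3 and C5-H follows from the diene geometry (tether outside, methyl inside) combined with the endo transition state (acyl group under the diene, C4 exo), the C5/C6 relation follows from the E dienophile, and the absolute sense comes from the benzyl group of the (R)-auxiliary, which blocks one face of the chelate so that the diene bonds to the Re face at C6. The step needs endo over exo selectivity, which the Lewis acid raises, face selectivity, which the chelate sets, and chemoselectivity, which is secured because the isolated C13=C14 alkene and the arene are neither conjugated nor within reach. The low temperature also suppresses the 1,5-hydrogen shift of the inside methyl group.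

**Step 12**
Reactants: 23 cycloadduct
Product: 25 (1R,4aR,8aR)-4-{(3E)-5-[2-methoxy-5-(methoxycarbonyl)phenyl]-3-methylpent-3-en-1-yl}-3,4a,8,8-tetramethyl-1,2,4a,5,6,7,8,8a-octahydronaphthalene-1-carboxylic acid, via peroxy acid 24 (not isolated)
Conditions: LiOH, H2O2, THF/H2O, 0 °C; then Na2SO3; then 1 M HCl to pH 3
Reagents that add atoms: hydrogen peroxide (as LiOOH), OO
Why: Hydroperoxide-mediated cleavage of an N-acyl oxazolidinone attacks the exocyclic carbonyl even when it is hindered and is much faster than hydrolysis of the electron-rich methyl benzoate, and sulfite reduces the percarboxylate before acidification so that the alkenes are not epoxidised.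

**Step 13**
Reactants: 25 acid
Product: 27 methyl 4-methoxy-3-{(2E)-3-methyl-5-[(4aR,8aR)-2,5,5,8a-tetramethyl-3,4,4a,5,6,7,8,8a-octahydronaphthalen-1-yl]pent-2-en-1-yl}benzoate, via thiohydroxamate ester 26 (not isolated)
Conditions: N-hydroxypyridine-2-thione, DCC, CH2Cl2, 0 °C, dark; then t-BuSH, visible light, rt
Reagents that add atoms: none
Why: In the Barton reductive decarboxylation the secondary C6 radical formed on loss of CO2 takes hydrogen from the thiol faster than it can reach any alkene, which turns C6 into CH2 and leaves C5 and C10 untouched.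

**Step 14**
Reactants: 27 methyl ether methyl ester
Product: 28 4-hydroxy-3-{(2E)-3-methyl-5-[(4aR,8aR)-2,5,5,8a-tetramethyl-3,4,4a,5,6,7,8,8a-octahydronaphthalen-1-yl]pent-2-en-1-yl}benzoic acid (target)
Conditions: EtSNa (10 equiv), DMF, 110 °C; then cold 1 M HCl
Reagents that add atoms: none
Why: Thiolate SN2 demethylation cleaves both the aryl methyl ether (its phenoxide is stabilised by the para carboxyl group) and the methyl ester under non-acidic conditions, so that neither chroman formation nor alkene migration should occur.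

**Compound list**
1 | 2,2-dimethylpent-4-en-1-ol | C=CCC(C)(C)CO | starting material
2 | tert-butyl[(2,2-dimethylpent-4-en-1-yl)oxy]dimethylsilane | C=CCC(C)(C)CO[Si](C)(C)C(C)(C)C | intermediate
3 | but-2-yn-1-ol | CC#CCO | starting material
4 | isopropenylmagnesium bromide | C=C(C)[Mg]Br | starting material
5 | 3-methyl-4-(prop-1-en-2-yl)-2,5-dihydro-1,2-oxamagnesole (chelated alkenylmagnesium alkoxide) | CC1=C(C(C)=C)CO[Mg]1 | intermediate
6 | (2Z)-3-iodo-2-(prop-1-en-2-yl)but-2-en-1-ol | C=C(C)/C(CO)=C(\C)I | intermediate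
7 | 9-{5-[(tert-butyldimethylsilyl)oxy]-4,4-dimethylpentyl}-9-borabicyclo[3.3.1]nonane | CC(C)(CCCB1C2CCCC1CCC2)CO[Si](C)(C)C(C)(C)C | intermediate
8 | (2Z)-8-[(tert-butyldimethylsilyl)oxy]-3,7,7-trimethyl-2-(prop-1-en-2-yl)oct-2-en-1-ol | C=C(C)/C(CO)=C(\C)CCCC(C)(C)CO[Si](C)(C)C(C)(C)C | intermediate
9 | {[(6Z)-7-(bromomethyl)-2,2,6,8-tetramethylnona-6,8-dien-1-yl]oxy}(tert-butyl)dimethylsilane | C=C(C)/C(CBr)=C(\C)CCCC(C)(C)CO[Si](C)(C)C(C)(C)C | intermediate
10 | 1-(trimethylsilyl)propyne | CC#C[Si](C)(C)C | starting material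
11 | 3-lithio-1-(trimethylsilyl)propyne | [Li]CC#C[Si](C)(C)C | intermediate
12 | tert-butyldimethyl({(6E)-2,2,6,8-tetramethyl-7-[4-(trimethylsilyl)but-3-yn-1-yl]nona-6,8-dien-1-yl}oxy)silane | C=C(C)/C(CCC#C[Si](C)(C)C)=C(\C)CCCC(C)(C)CO[Si](C)(C)C(C)(C)C | intermediate
13 | (6E)-7-(but-3-yn-1-yl)-2,2,6,8-tetramethylnona-6,8-dien-1-ol | C=C(C)/C(CCC#C)=C(\C)CCCC(C)(C)CO | intermediate
14 | methyl 3-(bromomethyl)-4-methoxybenzoate | COC(=O)c1ccc(OC)c(CBr)c1 | starting material
15 | (E)-alkenyldimethylalane of 13, carried as its dimethylaluminium alkoxide | C=C(C)/C(CC/C(C)=C/[Al](C)C)=C(\C)CCCC(C)(C)CO[Al](C)C | intermediate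
16 | methyl 3-[(2E,6E)-12-hydroxy-3,7,11,11-tetramethyl-6-(prop-1-en-2-yl)dodeca-2,6-dien-1-yl]-4-methoxybenzoate | C=C(C)/C(CC/C(C)=C/Cc1cc(C(=O)OC)ccc1OC)=C(\C)CCCC(C)(C)CO | intermediate
17 | methyl 4-methoxy-3-[(2E,6E)-3,7,11,11-tetramethyl-12-oxo-6-(prop-1-en-2-yl)dodeca-2,6-dien-1-yl]benzoate | C=C(C)/C(CC/C(C)=C/Cc1cc(C(=O)OC)ccc1OC)=C(\C)CCCC(C)(C)C=O | intermediate
18 | diethylphosphonoacetic acid | CCOP(=O)(CC(=O)O)OCC | starting material
19 | (R)-4-benzyl-1,3-oxazolidin-2-one | O=C1N[C@H](Cc2ccccc2)CO1 | starting material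
20 | (diethoxyphosphoryl)acetic pivalic anhydride | CCOP(=O)(CC(=O)OC(=O)C(C)(C)C)OCC | intermediate
21 | diethyl {2-[(4R)-4-benzyl-2-oxo-1,3-oxazolidin-3-yl]-2-oxoethyl}phosphonate | CCOP(=O)(CC(=O)N1[C@H](Cc2ccccc2)COC1=O)OCC | intermediate
22 | trienimide, (2E,6E,12E), (4R)-auxiliary (full name in step 10) | C=C(C)/C(CC/C(C)=C/Cc1cc(C(=O)OC)ccc1OC)=C(\C)CCCC(C)(C)/C=C/C(=O)N2[C@H](Cc3ccccc3)COC2=O | intermediate
23 | Diels–Alder adduct, 5R,6R,10R, (4R)-auxiliary (full name in step 11) | CC1=C(CC/C(C)=C/Cc2cc(C(=O)OC)ccc2OC)[C@]3(C)CCCC(C)(C)[C@H]3[C@H](C(=O)N4[C@H](Cc5ccccc5)COC4=O)C1 | intermediate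
24 | C6 peroxycarboxylic acid of the bicycle | CC1=C(CC/C(C)=C/Cc2cc(C(=O)OC)ccc2OC)[C@]3(C)CCCC(C)(C)[C@H]3[C@H](C(=O)OO)C1 | intermediate
25 | C6 carboxylic acid, (1R,4aR,8aR) (full name in step 12) | CC1=C(CC/C(C)=C/Cc2cc(C(=O)OC)ccc2OC)[C@]3(C)CCCC(C)(C)[C@H]3[C@H](C(=O)O)C1 | intermediate
26 | 2-thioxopyridin-1(2H)-yl ester of 25 | CC1=C(CC/C(C)=C/Cc2cc(C(=O)OC)ccc2OC)[C@]3(C)CCCC(C)(C)[C@H]3[C@H](C(=O)On4ccccc4=S)C1 | intermediate
27 | methyl 4-methoxy-3-{(2E)-3-methyl-5-[(4aR,8aR)-2,5,5,8a-tetramethyl-3,4,4a,5,6,7,8,8a-octahydronaphthalen-1-yl]pent-2-en-1-yl}benzoate | CC1=C(CC/C(C)=C/Cc2cc(C(=O)OC)ccc2OC)[C@]3(C)CCCC(C)(C)[C@H]3CC1 | intermediate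
28 | 4-hydroxy-3-{(2E)-3-methyl-5-[(4aR,8aR)-2,5,5,8a-tetramethyl-3,4,4a,5,6,7,8,8a-octahydronaphthalen-1-yl]pent-2-en-1-yl}benzoic acid | CC1=C(CC/C(C)=C/Cc2cc(C(=O)O)ccc2O)[C@]2(C)CCCC(C)(C)[C@H]2CC1 | target

**Totals:** 14 steps in all. The longest linear sequence is 12 steps (steps 2–8 and 10–14, from but-2-yn-1-ol).

**Steps most likely to fail**

**Step 11.** The fully substituted, twisted diene may reach the s-cis geometry only with difficulty, and C5 sits next to quaternary C4. Cycloaddition may therefore be slower than Lewis acid-induced degradation of the diene. Face and endo selectivity may also erode if higher temperature is needed.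
The fallback replaces the bulky chelated imide by the smaller iminium activation of an enal. It sets out from 17 and comes back at 25.
- Wittig reaction of 17 with (triphenylphosphoranylidene)acetaldehyde in warm toluene should give the (2E,6E,12E)-trienal F1.
- An intramolecular Diels–Alder reaction under iminium catalysis follows. The catalyst is the trifluoroacetate salt of (2R,5R)-5-benzyl-2-tert-butyl-3-methylimidazolidin-4-one in MeCN/H2O. This is the catalyst enantiomer that leaves the Re face at C6 open, and it should give the (5R,6R,10R)-6-formyl bicycle F2.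
- Pinnick oxidation (NaClO2, NaH2PO4, excess 2-methylbut-2-ene) leads to 25.

**Step 2.** Addition of the branched alkenyl Grignard reagent to the internal alkyne may be slow. Copper-induced homocoupling of the reagent may compete. The alkenylmagnesium species may also lose its geometry before iodinolysis.
The fallback builds the tetrasubstituted alkene from a beta-keto ester instead. It sets out from 2 (as its borane 7) and comes back at 12, so it replaces steps 2–5.
- Methyl acetoacetate is alkylated with (4-iodobut-1-yn-1-yl)trimethylsilane (NaH, THF/DMF) to give methyl 2-acetyl-6-(trimethylsilyl)hex-5-ynoate F3.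
- E-selective enol triflation under non-chelating two-phase conditions (Tf2O, aqueous Me4NOH, toluene) gives the (E)-enol triflate F4.
- Stereoretentive B-alkyl Suzuki coupling of F4 with 7 (PdCl2(dppf), Cs2CO3) gives the tetrasubstituted enoate F5.
- Excess MeLi gives the tertiary allylic alcohol F6.
- Syn-elimination with methyl N-(triethylammoniosulfonyl)carbamate toward a methyl group gives 12.

**Step 7.** Residual Me3Al may transfer methyl to the benzylpalladium species or attack the ester, and transmetalation from the alkoxide-bearing alane may stall.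
The fallback reverses the polarity of the C14–C15 coupling. It sets out from 13 and 14 and comes back at 16.
- The same carboalumination of 13 is quenched with I2 to give the isolable (E)-alkenyl iodide F7.
- Compound 14 is converted with zinc dust and LiCl in THF into the benzylic zinc bromide F8.
- Negishi coupling of F7 with F8 (Pd(PPh3)4, THF, rt) gives 16.

**Further compounds**
F1 | step 11 | methyl 4-methoxy-3-[(2E,6E,12E)-3,7,11,11-tetramethyl-14-oxo-6-(prop-1-en-2-yl)tetradeca-2,6,12-trien-1-yl]benzoate | C=C(C)/C(CC/C(C)=C/Cc1cc(C(=O)OC)ccc1OC)=C(\C)CCCC(C)(C)/C=C/C=O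
F2 | step 11 | methyl 3-{(2E)-5-[(4R,4aR,8aR)-4-formyl-2,5,5,8a-tetramethyl-3,4,4a,5,6,7,8,8a-octahydronaphthalen-1-yl]-3-methylpent-2-en-1-yl}-4-methoxybenzoate | CC1=C(CC/C(C)=C/Cc2cc(C(=O)OC)ccc2OC)[C@]3(C)CCCC(C)(C)[C@H]3[C@H](C=O)C1
F3 | step 2 | methyl 2-acetyl-6-(trimethylsilyl)hex-5-ynoate | COC(=O)C(CCC#C[Si](C)(C)C)C(C)=O
F4 | step 2 | methyl (2E)-3-{[(trifluoromethyl)sulfonyl]oxy}-2-[4-(trimethylsilyl)but-3-yn-1-yl]but-2-enoate | COC(=O)/C(CCC#C[Si](C)(C)C)=C(\C)OS(=O)(=O)C(F)(F)F
F5 | step 2 | methyl (2E)-8-[(tert-butyldimethylsilyl)oxy]-3,7,7-trimethyl-2-[4-(trimethylsilyl)but-3-yn-1-yl]oct-2-enoate | COC(=O)/C(CCC#C[Si](C)(C)C)=C(\C)CCCC(C)(C)CO[Si](C)(C)C(C)(C)C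
F6 | step 2 | (3E)-9-[(tert-butyldimethylsilyl)oxy]-2,4,8,8-tetramethyl-3-[4-(trimethylsilyl)but-3-yn-1-yl]non-3-en-2-ol | CC(C)(O)/C(CCC#C[Si](C)(C)C)=C(\C)CCCC(C)(C)CO[Si](C)(C)C(C)(C)C
F7 | step 7 | (6E,10E)-11-iodo-2,2,6,10-tetramethyl-7-(prop-1-en-2-yl)undeca-6,10-dien-1-ol | C=C(C)/C(CC/C(C)=C/I)=C(\C)CCCC(C)(C)CO
F8 | step 7 | [2-methoxy-5-(methoxycarbonyl)benzyl]zinc bromide | COC(=O)c1ccc(OC)c(C[Zn]Br)c1
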